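| flask | left-handed substrate | right-handed substrate | solid reagent | free catalyst | racemization catalyst | remark | time |
|---|---|---|---|---|---|---|---|
| zeta | 0.17 M | 0.17 M | 0.24 M | 12 mM | 7.2 mM | run made earlier |  |
| epsilon | 0.26 M | 0.26 M | 0.24 M | 12 mM | 7.2 mM | run made earlier |  |
| gamma | 0.12 M | 0.12 M | 0.24 M | 12 mM | 14 mM | run made earlier |  |
| flask | 0.12 M | 0.12 M | 0.240 M | 12 mM | 7.2 mM |  | 15 h |

| run | time / h | left-handed product / % | right-handed product / % |
|---|---|---|---|
| zeta | 0.833 | 6.7 | 1.3 |
| zeta | 2.50 | 15.0 | 5.5 |
| zeta | 4.00 | 19.3 | 8.6 |
| zeta | 6.00 | 23.6 | 10.2 |
| zeta | 10.0 | 27.7 | 10.9 |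
| epsilon | 0.667 | 5.4 | 1.9 |
| epsilon | 1.33 | 9.3 | 4.1 |
| epsilon | 2.50 | 15.3 | 5.4 |
| epsilon | 5.00 | 21.7 | 8.9 |
| epsilon | 10.0 | 26.5 | 10.9 |
| gamma | 2.00 | 12.8 | 5.2 |
| gamma | 4.00 | 19.8 | 7.3 |
| gamma | 5.00 | 22.2 | 9.6 |
| gamma | 8.00 | 27.0 | 11.7 |
| gamma | 10.0 | 28.7 | 11.4 |

(scatter of a reading: 0.5 percentage points)

- left-handed product and right-handed product together, in percent of the left-handed substrate and right-handed substrate charged together, at 15 h
- excess of left-handed product over right-handed product in the product at 15 h
- whether the exchange between left-handed substrate and right-handed substrate keeps pace with the reaction: how far the product's excess at 15 h gets from its value without exchange to its value with instant exchange (above 80% keeps pace, below 20% hardly takes part, else lags behind)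

- free catalyst is single-handed; left-handed substrate and right-handed substrate are mirror images of each other, charged as a racemate, each of them at the stated concentration
- given per volume of solution although it is solid: solid reagent
- candidate steps: left-handed substrate + racemization catalyst <-> right-handed substrate + racemization catalyst; partner + free catalyst + left-handed substrate -> free catalyst + left-handed product; 2 racemization catalyst -> spent catalyst A; partner + free catalyst -> spent catalyst B; solid reagent <-> partner; partner + free catalyst + right-handed substrate -> free catalyst + right-handed product
- at the start none of the solid reagent is in solution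
- an excess is below zero if the other one leads

1. The ratio of two loads is the place to begin: in the gamma run the load, meaning the natural logarithm of both substrates charged over both substrates unreacted, is 0.383 at 5.00 h and 0.512 at 10.0 h, a ratio of 1.34.

2. Both product steps and the step to spent catalyst B carry [partner] and [free catalyst], and the percent curves of zeta, epsilon and gamma nearly coincide, so I take it that each bit of catalyst lost buys the same load, whatever [partner] is.

3. While solid reagent remains I freeze [partner] near its solubility, which makes [free catalyst] fall exponentially, so the ratio minus one is the share of catalyst surviving 5.00 h: 0.339, a life of 4.62 h.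

4. The load's ceiling is then 0.579, and dividing by the catalyst charged gives the load capacity of 48.3 L mol⁻¹, the load bought per mole per litre of free catalyst.

5. For this flask, which has gamma's substrate and free catalyst charges but 7.2 mM of racemization catalyst against gamma's 14 mM (a difference I ignore), the load at 15 h is 0.556, so I commit to a yield of 42.7%.

6. Now the ledger of the solid reagent, which with the substrates is the limiting reagent on paper, 0.240 M against 0.240 M: products take 0.102 M, catalyst death takes at most 12 mM, and 0.126 M stays dissolved or solid, more than the catalyst can still claim, so in my reckoning the catalyst ends this flask.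

The forecast, made from the same runs, gave a yield of 42.5% (40.5% to 45.5%), an excess of 41.5% (38% to 45%) and an exchange that "hardly takes part", holding that “exchange is negligible, probably because that catalyst is slow or dies early”.

The flask gives a yield of 43.1% against my 42.7%, an excess of 40.7%, and an exchange that lags behind, getting 38% of the way.

    left-handed substrate + racemization catalyst ⇌ right-handed substrate + racemization catalyst, rate k1*[racemization catalyst]*[left-handed substrate] forward; the back reaction follows from the equilibrium constant (k = 0.0130 L mol⁻¹ s⁻¹)
    partner + free catalyst + left-handed substrate → free catalyst + left-handed product (k = 0.0500 L² mol⁻² s⁻¹)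
    2 racemization catalyst → spent catalyst A (k = 0.0190 L mol⁻¹ s⁻¹)
    partner + free catalyst → spent catalyst B (k = 6.60 × 10⁻⁴ L mol⁻¹ s⁻¹)
    solid reagent ⇌ partner, rate k5*(cs5 - [partner]) while solid is left; crystals form when [partner] > cs5 (solubility = 0.0840 M, k = 0.00620 s⁻¹)
    partner + free catalyst + right-handed substrate → free catalyst + right-handed product (k = 0.0180 L² mol⁻² s⁻¹)

At 0.620 h in this flask the half-life of left-handed substrate by the forward exchange alone is 3.3 h, shorter than the 12 h half-life of right-handed substrate by its product step. But in this flask racemization catalyst is down to 40.4% of its charge at 1.50 h and 6.34% of its charge at 15.0 h. On the neighbour flask charged with 0.0048 M of free catalyst, you multiply the load capacity by that charge and by the same share of catalyst lost by 15 h as in step 5, which gives a load of 0.223 and a yield of 20.0%. The computed yield there is 20.6%, with [partner] at 0.0840 M.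

(The runs are simulated for substances that don't exist, and the scatter is random.)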